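**Retrosynthetic overview**
1. Target 19 ← hydrogenolysis of five benzyl ethers ← O7''-sulfation ← selective removal of the O7''-MOM group ← fully protected 3,8''-linked flavanone–flavone 16.
2. 16 ← enol silane 13 + 4-(benzyloxy)benzaldehyde 4: one-pot enantioselective aldol/SNAr annulation that forms C2–C3 and O1–C8a (the aldehyde oxygen becomes O1) and closes the flavanone pyranone ring C, the last ring formed.
3. Enabling feature: in ring A, C8a is ortho to the C4 carbonyl and meta to O5 and O7, so a fluorine at C8a is an activated SNAr leaving group; C3, flanked by the C4 ketone and flavone carbon C8'', is the enolisable carbon; the fluoride released re-activates the next enol silane.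
4. 13 ← ketone 12 ← Pd-catalysed α-arylation of 2-fluoro-4,6-bis(benzyloxy)acetophenone 11 (from 5-fluororesorcinol 9) with 8-iodoflavone 8.
5. 8 ← phloroacetophenone 1 by O7''-MOM/O5''-benzyl differentiation, chalcone formation, oxidative closure of the flavone pyranone ring C'' (the first ring formed) and C8''-iodination; all carbocyclic rings are bought.

Key step: step 10

Remark: sulfate monoesters are handled as salts but drawn as the free acid, the acid form of the target being released on an H+ resin; unprimed locants belong to the flavanone half and doubly primed ones to the flavone half.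

**Step 1**
Reactants: 1 1-(2,4,6-trihydroxyphenyl)ethanone
Product: 2 1-[2,6-dihydroxy-4-(methoxymethoxy)phenyl]ethanone
Conditions: MOMCl (1.05 equiv), i-Pr2NEt, CH2Cl2/THF, 0 °C
Reagents that add atoms: chloromethyl methyl ether, COCCl
Why: O-alkylation (MOM ether formation) should occur at the 4-OH, which is para to the acetyl group, the most acidic hydroxyl and the only one not hydrogen-bonded to the carbonyl, so one equivalent leaves both ortho hydroxyls free.

**Step 2**
Reactants: 2 1-[2,6-dihydroxy-4-(methoxymethoxy)phenyl]ethanone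
Product: 3 1-[2-(benzyloxy)-6-hydroxy-4-(methoxymethoxy)phenyl]ethanone
Conditions: BnBr (1.05 equiv), K2CO3, acetone, 56 °C
Reagents that add atoms: benzyl bromide, BrCc1ccccc1
Why: Williamson etherification should stop after one benzylation because the remaining ortho hydroxyl is locked in the hydrogen bond to the acetyl carbonyl and is far less nucleophilic.

**Step 3**
Reactants: 3 1-[2-(benzyloxy)-6-hydroxy-4-(methoxymethoxy)phenyl]ethanone; 4 4-(benzyloxy)benzaldehyde
Product: 5 (E)-1-[2-(benzyloxy)-6-hydroxy-4-(methoxymethoxy)phenyl]-3-[4-(benzyloxy)phenyl]prop-2-en-1-one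
Conditions: KOH, EtOH/THF, rt
Reagents that add atoms: none
Why: Claisen–Schmidt condensation of the acetophenone enolate with the non-enolisable aldehyde followed by E1cB dehydration should give the (E)-chalcone, the MOM and benzyl ethers being stable to hydroxide.

**Step 4**
Reactants: 5 (E)-1-[2-(benzyloxy)-6-hydroxy-4-(methoxymethoxy)phenyl]-3-[4-(benzyloxy)phenyl]prop-2-en-1-one
Product: 7 5-(benzyloxy)-2-[4-(benzyloxy)phenyl]-7-(methoxymethoxy)-4H-chromen-4-one, via racemic flavanone 6 (not isolated)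
Conditions: pyridine, piperidine (cat.), 95 °C; then I2 (1.1 equiv), 95 °C
Reagents that add atoms: none
Why: Base-mediated 6-endo-trig oxa-Michael cyclisation to the flavanone followed by iodine-mediated dehydrogenation (α-iodination, then elimination of HI) is the standard flavanone-to-flavone oxidation, and pyridine buffers the HI so that the MOM acetal should survive.

**Step 5**
Reactants: 7 5-(benzyloxy)-2-[4-(benzyloxy)phenyl]-7-(methoxymethoxy)-4H-chromen-4-one
Product: 8 5-(benzyloxy)-2-[4-(benzyloxy)phenyl]-8-iodo-7-(methoxymethoxy)-4H-chromen-4-one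
Conditions: NIS (1.2 equiv), DMF, rt
Reagents that add atoms: N-iodosuccinimide, O=C1CCC(=O)N1I
Why: Electrophilic aromatic iodination of a 5,7-dialkoxyflavone should go to C8'' (ortho to O7'' and O1'', para to O5''), because C6'' is flanked by two bulky alkoxy groups and ring B is deactivated by conjugation with the pyranone.

**Step 6**
Reactants: 9 5-fluorobenzene-1,3-diol
Product: 10 1-(2-fluoro-4,6-dihydroxyphenyl)ethanone
Conditions: AcOH, ZnCl2, 140 °C
Reagents that add atoms: acetic acid, CC(=O)O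
Why: Nencki (Friedel–Crafts) C-acylation of a resorcinol should occur para to one hydroxyl and ortho to the other, next to fluorine, in preference to the doubly flanked position between the hydroxyls, as in the acylation of orcinol.

**Step 7**
Reactants: 10 1-(2-fluoro-4,6-dihydroxyphenyl)ethanone
Product: 11 1-[2,4-bis(benzyloxy)-6-fluorophenyl]ethanone
Conditions: BnBr (2.5 equiv), K2CO3 (3 equiv), DMF, 50 °C
Reagents that add atoms: benzyl bromide, BrCc1ccccc1
Why: Williamson etherification of both phenols should proceed with excess reagent (the chelated ortho hydroxyl reacts last), while the phenoxide-bearing ring is too electron-rich for substitution of fluorine at this temperature.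

**Step 8**
Reactants: 8 5-(benzyloxy)-2-[4-(benzyloxy)phenyl]-8-iodo-7-(methoxymethoxy)-4H-chromen-4-one; 11 1-[2,4-bis(benzyloxy)-6-fluorophenyl]ethanone
Product: 12 1-[2,4-bis(benzyloxy)-6-fluorophenyl]-2-{5-(benzyloxy)-2-[4-(benzyloxy)phenyl]-7-(methoxymethoxy)-4-oxo-4H-chromen-8-yl}ethanone
Conditions: Pd2(dba)3 (2.5 mol%), XPhos (6 mol%), K3PO4, toluene, 90 °C
Reagents that add atoms: none
Why: Palladium-catalysed α-arylation of an aryl methyl ketone (Buchwald–Hartwig type) should give the mono-arylated ketone, the bulky biarylphosphine promoting coupling at the doubly ortho-substituted C8'' and the weak base sparing the aryl fluoride and the flavone.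

**Step 9**
Reactants: 12 1-[2,4-bis(benzyloxy)-6-fluorophenyl]-2-{5-(benzyloxy)-2-[4-(benzyloxy)phenyl]-7-(methoxymethoxy)-4-oxo-4H-chromen-8-yl}ethanone
Product: 13 8-{(Z)-2-[2,4-bis(benzyloxy)-6-fluorophenyl]-2-[(trimethylsilyl)oxy]ethenyl}-5-(benzyloxy)-2-[4-(benzyloxy)phenyl]-7-(methoxymethoxy)-4H-chromen-4-one
Conditions: Me3SiCl (2 equiv), LiN(SiMe3)2 (1.2 equiv), THF, −78 °C (in situ quench); non-aqueous work-up
Reagents that add atoms: chlorotrimethylsilane, C[Si](C)(C)Cl
Why: Silyl enol ether formation by deprotonation of the only acidic C–H (the doubly activated CH2) and O-silylation should give the (Z)-isomer, in which the two bulky aryl groups are trans.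

**Step 10**
Reactants: 13 8-{(Z)-2-[2,4-bis(benzyloxy)-6-fluorophenyl]-2-[(trimethylsilyl)oxy]ethenyl}-5-(benzyloxy)-2-[4-(benzyloxy)phenyl]-7-(methoxymethoxy)-4H-chromen-4-one; 4 4-(benzyloxy)benzaldehyde
Product: 16 (2R,3S)-5,7-bis(benzyloxy)-2-[4-(benzyloxy)phenyl]-3-{5-(benzyloxy)-2-[4-(benzyloxy)phenyl]-7-(methoxymethoxy)-4-oxo-4H-chromen-8-yl}chroman-4-one, via ammonium enolate 14 (not isolated), via anti-aldolate 15 (not isolated)
Conditions: 4 (1.5 equiv), N-(9-anthracenylmethyl)-O-allylcinchonidinium hydrogen difluoride (10 mol%), THF/toluene, −40 °C → rt; AcOH quench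
Reagents that add atoms: none
Why: Proposed new method: fluoride from the chiral ammonium bifluoride cleaves the O–Si bond of 13 (Me3SiF leaves) to give the ammonium (Z)-enolate 14, which adds through an open antiperiplanar transition state to the aldehyde carbon of 4 (C2–C3 bond) to give the anti-aldolate 15, whose alkoxide oxygen then attacks C8a of ring A and expels fluoride (O1–C8a bond), the fluoride re-entering the cycle so that the chiral cation is the only counter-ion ever present. The closest known reaction types are the quaternary ammonium fluoride-catalysed Mukaiyama-type aldol addition of enol silanes to aromatic aldehydes and the base-mediated SNAr cyclisation of 3-hydroxy-1-(2-fluoroaryl)propan-1-ones to chroman-4-ones, and what is new is their fusion into one fluoride-relay annulation. Ring C is closed by intramolecular nucleophilic aromatic substitution, a six-membered 6-exo-trig-type addition–elimination at C8a through an anionic σ-adduct stabilised by the ortho C4 carbonyl. C2 is set in the aldol event by the cinchonidinium cation, which is expected to leave the Re face of the aldehyde open (2R), and C3 by the anti preference of the open transition state together with thermodynamic control, since the acidic C3–H lets the two aryl groups settle trans-diequatorial (3S). The step needs the aldolate to cyclise faster than it reverts or is silylated, and the product not to ring-open by E1cB, which the C–F bond ortho to the ketone and meta to two alkoxy groups, the six-membered transition state, the low temperature and the irreversible loss of Me3SiF should secure, any O-silylated aldol being returned to 15 by fluoride. The enolate itself cannot reach C8a because a four-membered ring would result, so only the aldol oxygen is arylated.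

**Step 11**
Reactants: 16 (2R,3S)-5,7-bis(benzyloxy)-2-[4-(benzyloxy)phenyl]-3-{5-(benzyloxy)-2-[4-(benzyloxy)phenyl]-7-(methoxymethoxy)-4-oxo-4H-chromen-8-yl}chroman-4-one
Product: 17 (2R,3S)-5,7-bis(benzyloxy)-2-[4-(benzyloxy)phenyl]-3-{5-(benzyloxy)-2-[4-(benzyloxy)phenyl]-7-hydroxy-4-oxo-4H-chromen-8-yl}chroman-4-one
Conditions: HCl (cat.), MeOH/THF, 45 °C
Reagents that add atoms: none
Why: Acid-catalysed acetal (MOM ether) cleavage with methanol as acceptor should free only O7'', since benzyl ethers are inert and acid does not open the flavanone ring, so C2 is untouched and C3 can only stay in its more stable trans arrangement.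

**Step 12**
Reactants: 17 (2R,3S)-5,7-bis(benzyloxy)-2-[4-(benzyloxy)phenyl]-3-{5-(benzyloxy)-2-[4-(benzyloxy)phenyl]-7-hydroxy-4-oxo-4H-chromen-8-yl}chroman-4-one
Product: 18 5-(benzyloxy)-2-[4-(benzyloxy)phenyl]-8-{(2R,3S)-5,7-bis(benzyloxy)-2-[4-(benzyloxy)phenyl]-4-oxochroman-3-yl}-4-oxo-4H-chromen-7-yl hydrogen sulfate
Conditions: SO3·pyridine (5 equiv), pyridine, 50 °C; NaHCO3 work-up (sodium salt)
Reagents that add atoms: sulfur trioxide–pyridine complex, O=S(=O)([O-])[n+]1ccccc1
Why: O-Sulfation of the only free phenol with the SO3–pyridine complex should be clean, pyridine being too weak a base to epimerise C2 through E1cB ring opening.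

**Step 13**
Reactants: 18 5-(benzyloxy)-2-[4-(benzyloxy)phenyl]-8-{(2R,3S)-5,7-bis(benzyloxy)-2-[4-(benzyloxy)phenyl]-4-oxochroman-3-yl}-4-oxo-4H-chromen-7-yl hydrogen sulfate
Product: 19 8-[(2R,3S)-5,7-dihydroxy-2-(4-hydroxyphenyl)-4-oxochroman-3-yl]-5-hydroxy-2-(4-hydroxyphenyl)-4-oxo-4H-chromen-7-yl hydrogen sulfate
Conditions: H2 (1 atm), Pd/C (10% Pd on carbon), THF/MeOH, rt; then H+ cation-exchange resin, 0 °C
Reagents that add atoms: none
Why: Catalytic hydrogenolysis should remove the five benzyl ethers under neutral conditions that normally leave aryl sulfate salts, the flavone double bond, the chelated ketones and both stereocentres untouched.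

**Compound list**
1 | 1-(2,4,6-trihydroxyphenyl)ethanone | CC(=O)c1c(O)cc(O)cc1O | starting material
2 | 1-[2,6-dihydroxy-4-(methoxymethoxy)phenyl]ethanone | CC(=O)c1c(O)cc(OCOC)cc1O | intermediate
3 | 1-[2-(benzyloxy)-6-hydroxy-4-(methoxymethoxy)phenyl]ethanone | CC(=O)c1c(O)cc(OCOC)cc1OCc1ccccc1 | intermediate
4 | 4-(benzyloxy)benzaldehyde | O=Cc1ccc(OCc2ccccc2)cc1 | starting material
5 | (E)-1-[2-(benzyloxy)-6-hydroxy-4-(methoxymethoxy)phenyl]-3-[4-(benzyloxy)phenyl]prop-2-en-1-one | O=C(/C=C/c1ccc(OCc2ccccc2)cc1)c1c(O)cc(OCOC)cc1OCc1ccccc1 | intermediate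
6 | racemic 5-(benzyloxy)-2-[4-(benzyloxy)phenyl]-7-(methoxymethoxy)chroman-4-one (not isolated) | O=C1CC(c2ccc(OCc3ccccc3)cc2)Oc2cc(OCOC)cc(OCc3ccccc3)c12 | intermediate
7 | 5-(benzyloxy)-2-[4-(benzyloxy)phenyl]-7-(methoxymethoxy)-4H-chromen-4-one | O=c1cc(-c2ccc(OCc3ccccc3)cc2)oc2cc(OCOC)cc(OCc3ccccc3)c12 | intermediate
8 | 5-(benzyloxy)-2-[4-(benzyloxy)phenyl]-8-iodo-7-(methoxymethoxy)-4H-chromen-4-one | O=c1cc(-c2ccc(OCc3ccccc3)cc2)oc2c(I)c(OCOC)cc(OCc3ccccc3)c12 | intermediate
9 | 5-fluorobenzene-1,3-diol | Oc1cc(O)cc(F)c1 | starting material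
10 | 1-(2-fluoro-4,6-dihydroxyphenyl)ethanone | CC(=O)c1c(O)cc(O)cc1F | intermediate
11 | 1-[2,4-bis(benzyloxy)-6-fluorophenyl]ethanone | CC(=O)c1c(F)cc(OCc2ccccc2)cc1OCc1ccccc1 | intermediate
12 | 1-[2,4-bis(benzyloxy)-6-fluorophenyl]-2-{5-(benzyloxy)-2-[4-(benzyloxy)phenyl]-7-(methoxymethoxy)-4-oxo-4H-chromen-8-yl}ethanone | O=C(Cc1c(OCOC)cc(OCc2ccccc2)c2c(=O)cc(-c3ccc(OCc4ccccc4)cc3)oc12)c1c(F)cc(OCc2ccccc2)cc1OCc1ccccc1 | intermediate
13 | 8-{(Z)-2-[2,4-bis(benzyloxy)-6-fluorophenyl]-2-[(trimethylsilyl)oxy]ethenyl}-5-(benzyloxy)-2-[4-(benzyloxy)phenyl]-7-(methoxymethoxy)-4H-chromen-4-one | C[Si](C)(C)O/C(=C\c1c(OCOC)cc(OCc2ccccc2)c2c(=O)cc(-c3ccc(OCc4ccccc4)cc3)oc12)c1c(F)cc(OCc2ccccc2)cc1OCc1ccccc1 | intermediate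
14 | (Z)-enolate of 12 as ion pair with the catalyst cation (anion drawn; not isolated) | [O-]/C(=C\c1c(OCOC)cc(OCc2ccccc2)c2c(=O)cc(-c3ccc(OCc4ccccc4)cc3)oc12)c1c(F)cc(OCc2ccccc2)cc1OCc1ccccc1 | intermediate
15 | (2S,3R)-anti-aldolate, 1-[2,4-bis(benzyloxy)-6-fluorophenyl]-3-[4-(benzyloxy)phenyl]-2-{5-(benzyloxy)-2-[4-(benzyloxy)phenyl]-7-(methoxymethoxy)-4-oxo-4H-chromen-8-yl}-3-oxidopropan-1-one as ion pair with the catalyst cation (anion drawn; not isolated) | [O-][C@@H](c1ccc(OCc2ccccc2)cc1)[C@@H](C(=O)c1c(F)cc(OCc2ccccc2)cc1OCc1ccccc1)c1c(OCOC)cc(OCc2ccccc2)c2c(=O)cc(-c3ccc(OCc4ccccc4)cc3)oc12 | intermediate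
16 | (2R,3S)-5,7-bis(benzyloxy)-2-[4-(benzyloxy)phenyl]-3-{5-(benzyloxy)-2-[4-(benzyloxy)phenyl]-7-(methoxymethoxy)-4-oxo-4H-chromen-8-yl}chroman-4-one (2,3-trans) | O=C1c2c(OCc3ccccc3)cc(OCc3ccccc3)cc2O[C@@H](c2ccc(OCc3ccccc3)cc2)[C@@H]1c1c(OCOC)cc(OCc2ccccc2)c2c(=O)cc(-c3ccc(OCc4ccccc4)cc3)oc12 | intermediate
17 | (2R,3S)-5,7-bis(benzyloxy)-2-[4-(benzyloxy)phenyl]-3-{5-(benzyloxy)-2-[4-(benzyloxy)phenyl]-7-hydroxy-4-oxo-4H-chromen-8-yl}chroman-4-one | O=C1c2c(OCc3ccccc3)cc(OCc3ccccc3)cc2O[C@@H](c2ccc(OCc3ccccc3)cc2)[C@@H]1c1c(O)cc(OCc2ccccc2)c2c(=O)cc(-c3ccc(OCc4ccccc4)cc3)oc12 | intermediate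
18 | 5-(benzyloxy)-2-[4-(benzyloxy)phenyl]-8-{(2R,3S)-5,7-bis(benzyloxy)-2-[4-(benzyloxy)phenyl]-4-oxochroman-3-yl}-4-oxo-4H-chromen-7-yl hydrogen sulfate | O=C1c2c(OCc3ccccc3)cc(OCc3ccccc3)cc2O[C@@H](c2ccc(OCc3ccccc3)cc2)[C@@H]1c1c(OS(=O)(=O)O)cc(OCc2ccccc2)c2c(=O)cc(-c3ccc(OCc4ccccc4)cc3)oc12 | intermediate
19 | 8-[(2R,3S)-5,7-dihydroxy-2-(4-hydroxyphenyl)-4-oxochroman-3-yl]-5-hydroxy-2-(4-hydroxyphenyl)-4-oxo-4H-chromen-7-yl hydrogen sulfate | O=C1c2c(O)cc(O)cc2O[C@@H](c2ccc(O)cc2)[C@@H]1c1c(OS(=O)(=O)O)cc(O)c2c(=O)cc(-c3ccc(O)cc3)oc12 | target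

**Step count**
Total: 13 steps. Longest linear sequence: 11 steps (steps 1, 2, 3, 4, 5, 8, 9, 10, 11, 12, 13).

**Steps most likely to fail**

Step 10. The process at risk is weak facial discrimination within the ion pair, together with erosion of the C2 configuration by retro-aldol reaction and E1cB ring opening under naked-fluoride conditions. If only the sense of induction is wrong, the pseudoenantiomeric cinchoninium salt would be tried first. The fallback with known chemistry sets out from ketone 12. Enolisation with the chiral bromoborane 2-bromo-4,5-diphenyl-1,3-bis(p-tolylsulfonyl)-1,3,2-diazaborolidine (the antipode that directs the enolate to the Re face of the aldehyde) and i-Pr2NEt in CH2Cl2 at −78 °C, then addition of 4, should give through a closed chair transition state the syn aldol (2R,3R)-1-[2,4-bis(benzyloxy)-6-fluorophenyl]-3-[4-(benzyloxy)phenyl]-2-{5-(benzyloxy)-2-[4-(benzyloxy)phenyl]-7-(methoxymethoxy)-4-oxo-4H-chromen-8-yl}-3-hydroxypropan-1-one F1, which is isolated. NaH in THF at 0 °C should then close ring C by SNAr to the 2,3-cis flavanone (2R,3R)-5,7-bis(benzyloxy)-2-[4-(benzyloxy)phenyl]-3-{5-(benzyloxy)-2-[4-(benzyloxy)phenyl]-7-(methoxymethoxy)-4-oxo-4H-chromen-8-yl}chroman-4-one F2. This should epimerise at C3 in the same flask, or on brief treatment with DBU, to the trans isomer, coming back to the route at 16.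

Step 8. The process at risk is slow oxidative addition and reductive elimination at the doubly ortho-substituted C8'', so that hydrodeiodination of 8 and base-induced self-condensation of 11 take over. The fallback sets out from 8. Kosugi–Migita–Stille coupling with allyltributylstannane (Pd(PPh3)4, LiCl, DMF, 90 °C) should give 5-(benzyloxy)-2-[4-(benzyloxy)phenyl]-7-(methoxymethoxy)-8-(prop-2-en-1-yl)-4H-chromen-4-one F3. Lemieux–Johnson cleavage (OsO4 cat., NaIO4, 2,6-lutidine, dioxane/water) should give {5-(benzyloxy)-2-[4-(benzyloxy)phenyl]-7-(methoxymethoxy)-4-oxo-4H-chromen-8-yl}acetaldehyde F4. In parallel, 9 is benzylated (BnBr, K2CO3, DMF) to 1,3-bis(benzyloxy)-5-fluorobenzene F5 and brominated (NBS, MeCN) to 1,5-bis(benzyloxy)-2-bromo-3-fluorobenzene F6. Bromine–lithium exchange of F6 (n-BuLi, THF, −78 °C), transmetalation with CeCl3 and addition to F4 should give the racemic alcohol 1-[2,4-bis(benzyloxy)-6-fluorophenyl]-2-{5-(benzyloxy)-2-[4-(benzyloxy)phenyl]-7-(methoxymethoxy)-4-oxo-4H-chromen-8-yl}ethanol F7. Oxidation with Dess–Martin periodinane comes back to the route at 12.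

Step 12. The process at risk is incomplete sulfation of the phenol flanked by the C8'' substituent, and hydrolytic loss of the sulfate while the ionic, polybenzylated product is purified. The fallback sets out from 17. Sulfation with 2,2,2-trichloroethyl chlorosulfate (Et3N, DMAP, THF) should give the neutral, chromatographable diester 5-(benzyloxy)-2-[4-(benzyloxy)phenyl]-8-{(2R,3S)-5,7-bis(benzyloxy)-2-[4-(benzyloxy)phenyl]-4-oxochroman-3-yl}-4-oxo-4H-chromen-7-yl 2,2,2-trichloroethyl sulfate F8. Zn dust and HCO2NH4 in MeOH should remove the trichloroethyl group by reductive fragmentation, coming back to the route at 18.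

**Further compounds**
F1 | step 10 | (2R,3R)-1-[2,4-bis(benzyloxy)-6-fluorophenyl]-3-[4-(benzyloxy)phenyl]-2-{5-(benzyloxy)-2-[4-(benzyloxy)phenyl]-7-(methoxymethoxy)-4-oxo-4H-chromen-8-yl}-3-hydroxypropan-1-one | O[C@@H](c1ccc(OCc2ccccc2)cc1)[C@H](C(=O)c1c(F)cc(OCc2ccccc2)cc1OCc1ccccc1)c1c(OCOC)cc(OCc2ccccc2)c2c(=O)cc(-c3ccc(OCc4ccccc4)cc3)oc12
F2 | step 10 | (2R,3R)-5,7-bis(benzyloxy)-2-[4-(benzyloxy)phenyl]-3-{5-(benzyloxy)-2-[4-(benzyloxy)phenyl]-7-(methoxymethoxy)-4-oxo-4H-chromen-8-yl}chroman-4-one (2,3-cis) | O=C1c2c(OCc3ccccc3)cc(OCc3ccccc3)cc2O[C@@H](c2ccc(OCc3ccccc3)cc2)[C@H]1c1c(OCOC)cc(OCc2ccccc2)c2c(=O)cc(-c3ccc(OCc4ccccc4)cc3)oc12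
F3 | step 8 | 5-(benzyloxy)-2-[4-(benzyloxy)phenyl]-7-(methoxymethoxy)-8-(prop-2-en-1-yl)-4H-chromen-4-one | C=CCc1c(OCOC)cc(OCc2ccccc2)c2c(=O)cc(-c3ccc(OCc4ccccc4)cc3)oc12
F4 | step 8 | {5-(benzyloxy)-2-[4-(benzyloxy)phenyl]-7-(methoxymethoxy)-4-oxo-4H-chromen-8-yl}acetaldehyde | O=CCc1c(OCOC)cc(OCc2ccccc2)c2c(=O)cc(-c3ccc(OCc4ccccc4)cc3)oc12
F5 | step 8 | 1,3-bis(benzyloxy)-5-fluorobenzene | Fc1cc(OCc2ccccc2)cc(OCc2ccccc2)c1
F6 | step 8 | 1,5-bis(benzyloxy)-2-bromo-3-fluorobenzene | Brc1c(F)cc(OCc2ccccc2)cc1OCc1ccccc1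
F7 | step 8 | racemic 1-[2,4-bis(benzyloxy)-6-fluorophenyl]-2-{5-(benzyloxy)-2-[4-(benzyloxy)phenyl]-7-(methoxymethoxy)-4-oxo-4H-chromen-8-yl}ethanol | OC(Cc1c(OCOC)cc(OCc2ccccc2)c2c(=O)cc(-c3ccc(OCc4ccccc4)cc3)oc12)c1c(F)cc(OCc2ccccc2)cc1OCc1ccccc1
F8 | step 12 | 5-(benzyloxy)-2-[4-(benzyloxy)phenyl]-8-{(2R,3S)-5,7-bis(benzyloxy)-2-[4-(benzyloxy)phenyl]-4-oxochroman-3-yl}-4-oxo-4H-chromen-7-yl 2,2,2-trichloroethyl sulfate | O=C1c2c(OCc3ccccc3)cc(OCc3ccccc3)cc2O[C@@H](c2ccc(OCc3ccccc3)cc2)[C@@H]1c1c(OS(=O)(=O)OCC(Cl)(Cl)Cl)cc(OCc2ccccc2)c2c(=O)cc(-c3ccc(OCc4ccccc4)cc3)oc12
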